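## Plan

- **Cuts:** first the benzyl helper on the C5 oxygen. Then O1–C8a and C4–C4a of the dihydropyran ring are cut together, which leaves 3-(benzyloxy)benzyne and a trans-2-aryl-4-methyloxetane. Then the oxetane O–C(methyl) bond (back to a syn-1,3-diol monotosylate) and the carbonyl–C1' bond to the naphthalene.
- **Enabling feature:** on the benzo ring of the chroman, O1 (on C8a) is meta and C4 (on C4a) is ortho to the C5 oxygen. This is the pattern in which a 3-alkoxybenzyne takes up a nucleophile (far carbon) and an electrophile (near carbon). C4 also sits on naphthalene C1', para to the C4' methoxy group, so a C4–O bond ionises easily.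
- **Forward order:** the four-carbon chain is joined to the naphthalene (aryllithium plus Weinreb amide). The temporary oxetane ring is closed. The benzo ring is then inserted into the benzylic C–O bond, so the four-membered ring grows to the six-membered pyran ring. Debenzylation comes last.
- **Stereochemistry:** C2 comes from methyl (S)-3-hydroxybutanoate and is inverted once, in the oxetane closure, to R. The benzylic centre comes from a 1,3-syn reduction and is handed on to C4 (S, 2,4-trans) in the insertion, where retention and peri strain point the same way.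

Key step: step 9

Remark: the SMILES reads as (2R,4S), which is the 2,4-trans chroman (methyl pseudo-equatorial, naphthyl pseudo-axial). Compounds 1, 3 and 12 are taken as commercial.

## Route

Step 1
Reactants: 1 1,8-dimethoxynaphthalene
Product: 2 1-bromo-4,5-dimethoxynaphthalene
Conditions: NBS (1.0 equiv), MeCN, 0 °C to rt, dark
Reagents that add atoms: N-bromosuccinimide, O=C1CCC(=O)N1Br
Why: Electrophilic aromatic bromination, in which each methoxy group activates its own para position most, the two para positions are equivalent, and one equivalent of NBS should stop at the monobromide.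

Step 2
Reactants: 3 methyl (S)-3-hydroxybutanoate
Product: 4 (S)-3-hydroxy-N-methoxy-N-methylbutanamide
Conditions: MeNH(OMe)·HCl (1.5 equiv), iPrMgCl (4.2 equiv), THF, −20 to 0 °C; aq NH4Cl
Reagents that add atoms: N,O-dimethylhydroxylamine hydrochloride, Cl.CNOC
Why: Weinreb amide formation by aminolysis of the ester with the magnesium amide made in the flask, in which the carbinol centre lies beta to the carbonyl group and is not touched.

Step 3
Reactants: 2 1-bromo-4,5-dimethoxynaphthalene; 4 (S)-3-hydroxy-N-methoxy-N-methylbutanamide
Product: 7 (S)-1-(4,5-dimethoxynaphthalen-1-yl)-3-hydroxybutan-1-one, via chloromagnesium alkoxide 5 (not isolated), via aryllithium 6 (not isolated)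
Conditions: 4, iPrMgCl (1.0 equiv), THF, −20 °C; second flask: 2 (1.2 equiv), n-BuLi (1.2 equiv), THF, −78 °C; 5 cannulated into 6, −78 to 0 °C; 1 M aq HCl, 0 °C
Reagents that add atoms: none
Why: Weinreb ketone synthesis, in which bromine–lithium exchange gives 6, 6 adds once to the amide carbonyl of the pre-formed alkoxide 5, and the chelated tetrahedral adduct lasts until the quench, so that over-addition and retro-aldol cleavage are avoided and the carbinol centre is kept.

Step 4
Reactants: 7 (S)-1-(4,5-dimethoxynaphthalen-1-yl)-3-hydroxybutan-1-one
Product: 9 (1S,3S)-1-(4,5-dimethoxynaphthalen-1-yl)butane-1,3-diol, via diethylboron chelate 8 (not isolated)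
Conditions: Et2BOMe (1.1 equiv), THF/MeOH 4:1, −78 °C; NaBH4 (1.2 equiv), −78 to −40 °C; pH 7 buffer, then repeated evaporation from MeOH
Reagents that add atoms: none
Why: Narasaka–Prasad reduction, in which the six-membered boron chelate 8 holds the methyl group equatorial and takes external hydride along the axial path, so that the existing (S)-carbinol sets the new benzylic centre as S (1,3-syn).

Step 5
Reactants: 9 (1S,3S)-1-(4,5-dimethoxynaphthalen-1-yl)butane-1,3-diol
Product: 10 (2S,4S)-4-(4,5-dimethoxynaphthalen-1-yl)-4-hydroxybutan-2-yl 4-methylbenzenesulfonate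
Conditions: TsCl (1.05 equiv), pyridine, CH2Cl2, 0 °C
Reagents that add atoms: 4-toluenesulfonyl chloride, Cc1ccc(cc1)S(=O)(=O)Cl
Why: Sterically controlled monosulfonylation, in which the methyl carbinol is far less hindered than the carbinol flanked by naphthalene C2'–H and the peri C8'–H, and no stereocentre is touched.

Step 6
Reactants: 10 (2S,4S)-4-(4,5-dimethoxynaphthalen-1-yl)-4-hydroxybutan-2-yl 4-methylbenzenesulfonate
Product: 11 (2S,4R)-2-(4,5-dimethoxynaphthalen-1-yl)-4-methyloxetane
Conditions: KOtBu (1.2 equiv), THF, 0 °C to rt; chromatography on Et3N-washed silica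
Reagents that add atoms: none
Why: Intramolecular Williamson etherification (4-exo-tet), in which the benzylic alkoxide displaces the tosylate with inversion, so that the (S)-carbinol carbon becomes the (R)-ring carbon and the syn-diol gives the trans-oxetane.

Step 7
Reactants: 12 2-bromobenzene-1,3-diol
Product: 13 3-(benzyloxy)-2-bromophenol
Conditions: BnBr (1.0 equiv), K2CO3 (1.1 equiv), acetone, reflux
Reagents that add atoms: benzyl bromide, BrCc1ccccc1
Why: Williamson O-alkylation of a symmetrical diol with one equivalent of halide, after which the monoether is separated from the diether and from recovered 12, and the bromine marks the carbon that will carry silicon.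

Step 8
Reactants: 13 3-(benzyloxy)-2-bromophenol
Product: 16 3-(benzyloxy)-2-(trimethylsilyl)phenyl trifluoromethanesulfonate, via silyl ether 14 (not isolated), via lithium silylphenolate 15 (not isolated)
Conditions: HMDS (0.7 equiv), THF, reflux, then evaporation; n-BuLi (1.1 equiv), THF, −78 °C; Tf2O (1.2 equiv), −78 °C to rt
Reagents that add atoms: hexamethyldisilazane, C[Si](C)(C)N[Si](C)(C)C; trifluoromethanesulfonic anhydride, O=S(=O)(OS(=O)(=O)C(F)(F)F)C(F)(F)F
Why: O-silylation, bromine–lithium exchange and retro-Brook (1,3 oxygen-to-carbon) silyl migration give phenolate 15, which Tf2O traps, and this is the standard entry to ortho-silylaryl triflates.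

Step 9
Reactants: 11 (2S,4R)-2-(4,5-dimethoxynaphthalen-1-yl)-4-methyloxetane; 16 3-(benzyloxy)-2-(trimethylsilyl)phenyl trifluoromethanesulfonate
Product: 19 (2R,4S)-5-(benzyloxy)-4-(4,5-dimethoxynaphthalen-1-yl)-2-methylchromane, via 3-(benzyloxy)benzyne 17 (not isolated), via oxonium zwitterion 18 (not isolated)
Conditions: 11 (1.0 equiv, 0.5 M), CsF (5 equiv), 18-crown-6 (2 equiv), 4 Å sieves, toluene, 40 °C; 16 (2.0 equiv) added over 6 h
Reagents that add atoms: none
Why: Proposed new method: fluoride removes the silyl group of 16 and expels triflate to give aryne 17, the exposed and strongly Lewis-basic oxetane oxygen of 11 adds to it to give the aryl(dialkyl)oxonium zwitterion 18, and the benzylic C–O bond of 18 ionises with release of ring strain while the neighbouring aryl carbanion captures the benzylic carbon, so that the aryne is inserted into the C–O sigma bond and the four-membered ring grows to the six-membered pyran ring. The closest known reaction types are the insertion of arynes into the benzylic C–O bond of aryl epoxides to give 2,3-dihydrobenzofurans and the oxygen-addition/intramolecular conjugate-addition annulation of arynes with ortho-hydroxychalcones to give 9-substituted xanthenes. The ring closes as a 6-exo-trig attack of the aryl carbanion on the exocyclic carbon of the O-methylated naphtho-para-quinone methide, which is the main resonance form of the cation. C2 is carried in unchanged from 11, and the new C4 centre should be S (2,4-trans) on two concurring grounds: least-motion collapse of the tight zwitterion on the face that oxygen leaves (retention, trans-oxetane to trans-chroman) and, if the ion pair relaxes, a half-chair transition state with the methyl group pseudo-equatorial and the naphthyl group pseudo-axial to escape the peri (A1,3) clash with the benzyloxy group. The orientation on the aryne follows from the benzyloxy group beside the triple bond, which distorts 17 so that the far carbon is the more linear and electrophilic one and the charge builds up on the carbon next to the inductively withdrawing C–O bond, and this places oxygen on C8a and carbon on C4a. The choice between the two C–O bonds of 18 is secured by the para-methoxy group of the naphthalene, which makes only the benzylic bond ionisable, and the basic medium without acidic C–H or O–H bonds protects the acid-labile oxetane and leaves the aryl anion no proton source other than the C3 hydrogens.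

Step 10
Reactants: 19 (2R,4S)-5-(benzyloxy)-4-(4,5-dimethoxynaphthalen-1-yl)-2-methylchromane
Product: 20 cladonaphchrom A, (2R,4S)-4-(4,5-dimethoxynaphthalen-1-yl)-2-methylchroman-5-ol
Conditions: H2 (1 atm), Pd/C (10 wt % Pd on carbon), EtOAc/EtOH, rt
Reagents that add atoms: none
Why: Hydrogenolysis of a benzyl aryl ether, in which the O1–C2 bond is not benzylic and C4 bears no heteroatom, so that the ring, the methyl ethers and both stereocentres should persist.

## Compound list

1 | 1,8-dimethoxynaphthalene | COc1cccc2cccc(OC)c12 | starting material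
2 | 1-bromo-4,5-dimethoxynaphthalene | COc1cccc2c(Br)ccc(OC)c12 | intermediate
3 | methyl (S)-3-hydroxybutanoate | C[C@H](O)CC(=O)OC | starting material
4 | (S)-3-hydroxy-N-methoxy-N-methylbutanamide | C[C@H](O)CC(=O)N(C)OC | intermediate
5 | chloromagnesium alkoxide of 4 | C[C@H](O[Mg]Cl)CC(=O)N(C)OC | intermediate
6 | (4,5-dimethoxynaphthalen-1-yl)lithium | [Li]c1ccc(OC)c2c(OC)cccc12 | intermediate
7 | (S)-1-(4,5-dimethoxynaphthalen-1-yl)-3-hydroxybutan-1-one | COc1cccc2c(C(=O)C[C@H](C)O)ccc(OC)c12 | intermediate
8 | O-diethylboryl chelate of 7 | COc1cccc2c(C(=O)C[C@H](C)OB(CC)CC)ccc(OC)c12 | intermediate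
9 | (1S,3S)-1-(4,5-dimethoxynaphthalen-1-yl)butane-1,3-diol | COc1cccc2c([C@@H](O)C[C@H](C)O)ccc(OC)c12 | intermediate
10 | (2S,4S)-4-(4,5-dimethoxynaphthalen-1-yl)-4-hydroxybutan-2-yl 4-methylbenzenesulfonate | COc1cccc2c([C@@H](O)C[C@H](C)OS(=O)(=O)c3ccc(C)cc3)ccc(OC)c12 | intermediate
11 | (2S,4R)-2-(4,5-dimethoxynaphthalen-1-yl)-4-methyloxetane | COc1cccc2c([C@@H]3C[C@@H](C)O3)ccc(OC)c12 | intermediate
12 | 2-bromobenzene-1,3-diol | Oc1cccc(O)c1Br | starting material
13 | 3-(benzyloxy)-2-bromophenol | Oc1cccc(OCc2ccccc2)c1Br | intermediate
14 | [3-(benzyloxy)-2-bromophenoxy]trimethylsilane | C[Si](C)(C)Oc1cccc(OCc2ccccc2)c1Br | intermediate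
15 | lithium 3-(benzyloxy)-2-(trimethylsilyl)phenolate | [Li]Oc1cccc(OCc2ccccc2)c1[Si](C)(C)C | intermediate
16 | 3-(benzyloxy)-2-(trimethylsilyl)phenyl trifluoromethanesulfonate | C[Si](C)(C)c1c(OCc2ccccc2)cccc1OS(=O)(=O)C(F)(F)F | intermediate
17 | 3-(benzyloxy)benzyne | C1#CC(OCc2ccccc2)=CC=C1 | intermediate
18 | O-aryl oxetanium zwitterion from 11 and 17 | COc1cccc2c([C@@H]3C[C@@H](C)[O+]3c4cccc(OCc5ccccc5)[c-]4)ccc(OC)c12 | intermediate
19 | (2R,4S)-5-(benzyloxy)-4-(4,5-dimethoxynaphthalen-1-yl)-2-methylchromane | COc1cccc2c([C@@H]3C[C@@H](C)Oc4cccc(OCc5ccccc5)c43)ccc(OC)c12 | intermediate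
20 | cladonaphchrom A | COc1cccc2c([C@@H]3C[C@@H](C)Oc4cccc(O)c43)ccc(OC)c12 | target

## Step count and risks

Total step count: 10. Longest linear sequence: 7 (steps 1, 3, 4, 5, 6, 9, 10).

**1. Step 9.**
- **What may go wrong:** proton transfer from C3 to the aryl anion of 18 would open the chain by elimination. Fluoride may intercept the oxonium ion. The ion pair may relax with loss of facial selectivity.
- **Fallback (known chemistry):** it sets out from 13, with 4 and 1 as partners, and comes back at 19. Mitsunobu etherification of 13 with the carbinol of 4 (PPh3, DIAD, toluene, 0 °C to rt, inversion) should give (R)-3-[3-(benzyloxy)-2-bromophenoxy]-N-methoxy-N-methylbutanamide F1. Bromine–lithium exchange (n-BuLi, THF, −78 °C) with Parham cyclisation onto the amide should give (R)-5-(benzyloxy)-2-methylchroman-4-one F2. NaBH4 in MeOH at 0 °C should give mainly (2R,4S)-5-(benzyloxy)-2-methylchroman-4-ol F3. Friedel–Crafts alkylation of 1 with the cation from F3 (BF3·OEt2, CH2Cl2, −40 °C) should then give 19. The para carbon of 1 attacks along the axial path anti to the C2 methyl group, which is the usual origin of 2,4-trans 4-arylchromans.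

**2. Step 5.**
- **What may go wrong:** sulfonylation may occur at the benzylic hydroxyl group, followed by ionisation and decomposition, or twice.
- **Fallback:** it sets out from 7 and comes back at 10. The leaving group is installed while only one hydroxyl group exists. TsCl in pyridine at 0 °C should give (S)-4-(4,5-dimethoxynaphthalen-1-yl)-4-oxobutan-2-yl 4-methylbenzenesulfonate F4, which is kept away from stronger base to hold back beta-elimination. The benzylic centre is then set by the catalyst and not by the substrate, in a Corey–Bakshi–Shibata reduction ((R)-Me-CBS oxazaborolidine, BH3·SMe2, THF, −20 °C), which should deliver 10.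

**3. Step 6.**
- **What may go wrong:** Grob-type fragmentation of the gamma-tosyloxy alkoxide, E2 elimination of the secondary tosylate, or acid-triggered opening of the oxetane during isolation.
- **Fallback:** it sets out from 10, avoids the oxetane and comes back at 20. Monobenzylation of 4-bromoresorcinol (BnBr, K2CO3, acetone) gives 5-(benzyloxy)-2-bromophenol F5. Its phenolate (Cs2CO3, DMF, 45 °C) displaces the tosylate of 10 with inversion and without forming the alkoxide. This should give (1S,3R)-3-[5-(benzyloxy)-2-bromophenoxy]-1-(4,5-dimethoxynaphthalen-1-yl)butan-1-ol F6. Ionisation of the benzylic alcohol (BF3·OEt2, CH2Cl2, −20 °C) then triggers an intramolecular Friedel–Crafts alkylation. The bromine blocks the other ortho position, so the ring can close only between the two oxygens, with the same peri-strain bias for 2,4-trans. The product should be (2R,4S)-5-(benzyloxy)-8-bromo-4-(4,5-dimethoxynaphthalen-1-yl)-2-methylchromane F7. H2 over Pd/C with Et3N in EtOAc/EtOH removes bromine and benzyl together to give 20.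

## Further compounds

F1 | step 9 | (R)-3-[3-(benzyloxy)-2-bromophenoxy]-N-methoxy-N-methylbutanamide | CON(C)C(=O)C[C@@H](C)Oc1cccc(OCc2ccccc2)c1Br
F2 | step 9 | (R)-5-(benzyloxy)-2-methylchroman-4-one | C[C@@H]1CC(=O)c2c(OCc3ccccc3)cccc2O1
F3 | step 9 | (2R,4S)-5-(benzyloxy)-2-methylchroman-4-ol | C[C@@H]1C[C@H](O)c2c(OCc3ccccc3)cccc2O1
F4 | step 5 | (S)-4-(4,5-dimethoxynaphthalen-1-yl)-4-oxobutan-2-yl 4-methylbenzenesulfonate | COc1cccc2c(C(=O)C[C@H](C)OS(=O)(=O)c3ccc(C)cc3)ccc(OC)c12
F5 | step 6 | 5-(benzyloxy)-2-bromophenol | Oc1cc(OCc2ccccc2)ccc1Br
F6 | step 6 | (1S,3R)-3-[5-(benzyloxy)-2-bromophenoxy]-1-(4,5-dimethoxynaphthalen-1-yl)butan-1-ol | COc1cccc2c([C@@H](O)C[C@@H](C)Oc3cc(OCc4ccccc4)ccc3Br)ccc(OC)c12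
F7 | step 6 | (2R,4S)-5-(benzyloxy)-8-bromo-4-(4,5-dimethoxynaphthalen-1-yl)-2-methylchromane | COc1cccc2c([C@@H]3C[C@@H](C)Oc4c(Br)ccc(OCc5ccccc5)c43)ccc(OC)c12
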